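## Structural features

The target is a briarane-type diterpenoid. Ring A (C1, C10, C11, C12, C13, C14; an 11-hydroxy-11-methyl-12-oxo-13-ene) is trans-fused along C1–C10 to the ten-membered carbocycle ring B (C1 to C10). Ring B carries the γ-lactone ring C (C7, O, C19, C17, C8) across C7–C8. There are eight stereocentres in two arrays that meet at the ring fusion: C11–C10–C1–C2 and C9–C8–C7, plus C17. C1 is an all-carbon quaternary centre, C8 and C11 are tertiary carbinols, and the C5=C6 olefin is trisubstituted and Z. The fragile groups are the α-ketol enone of ring A (sensitive to base, organometallics and one-electron reductants), the β-hydroxy lactone with its epimerisable C17 and allylic C7–O bond, and two secondary acetates. The real difficulty is ring B: a ten-membered ring with a Z-trisubstituted olefin must be closed beside a congested trans ring fusion, and C2, C7, C8 and C17 must then be set on a flexible ring. The key step uses the 1,5-relationship between oxygen-bearing C2 and olefinic C6 (C2–C3–C4–C5=C6), the retron of a Claisen rearrangement. Ring B can therefore be opened at C3–C4 and re-tied through oxygen (O–C6) as an eight-membered 2-methylene oxacycle fused to ring A.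

## Logic of the disconnections

37 to 34: the C9 acetate is removed and the C12 carbonyl is taken back to a silyl-protected carbinol, with silyl ethers on C9 and C11. The ring A ketol enone would not survive organolithium, titanium, hydride or samarium reagents. Ring A loses all reactive functionality. The forward demand is an endgame that tells C12–OH (allylic, oxidised by MnO2) from C9–OH (acetylated last) and from the two tertiary hydroxyls.

34 to 32 to 31: the C8–C17 bond is cut (aldol retron of the β-hydroxy lactone), then the C7–O acyl bond. Ring C and two stereocentres (C8, C17) disappear. The forward intramolecular Reformatsky closure must attack the C8 carbonyl face that gives the trans-fused lactone; C17 can be corrected by equilibration.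

31 to 30: the C7–O bond is cut back to the enolate of the C8 ketone. This removes the C7 stereocentre. It demands enolisation towards allylic C7 and not C9, and attack of the oxidant on one face.

30 to 26: C8=O is traced to an aryl-protected carbinol and the C2 acetate to a C2 ketone. The gain is that 26 holds a single carbonyl and the C8 mask is orthogonal to every silyl ether. The demands are a reagent-controlled reduction at C2 and an oxidative unmasking at C8 that leaves the ring A ethers alone.

26 to 25 (key): the C3–C4 bond is cut and O–C6 is reconnected. Ring B shrinks to an oxocane in which C2 is an enol ether carbon and C6 carries an isopropenyl group. The gain is a common-ring ether in place of a medium carbocycle, and the C2 oxygen is accounted for. The demand is a chair-like [3,3] shift that delivers Z geometry at C5=C6, on a substrate with no carbonyl group.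

25 to 24 to 22: the exocyclic C2=C3 bond is traced to the lactone carbonyl (C3 comes from a titanium methylidene), then the lactone C2–O bond is cut. This gives an open hydroxy acid. The demands are an eight-membered lactonisation of a neopentylic acid and a methylenation that meets no other carbonyl.

22 to 20 to 19 to 17: the acid comes from a tert-butyl ester. The C5–C6 bond is cut to an isopropenyl nucleophile and a C6 aldehyde, which comes from a terminal vinyl group by hydroboration and oxidation. The gain is a simple C6–C9 chain. C6 is a spectator centre that is erased in the key step.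

17 to 13 plus 14: the C8–C9 bond is cut to a C9 aldehyde and a γ-aryloxyallyl boron reagent. One step brings C6–C8, the masked C8 oxygen and the C9 stereocentre. The demand is reagent control at C9, because the aldehyde is flanked by two nearly equivalent quaternary carbons and offers little substrate bias.

13 to 7: functional group changes only (C9 aldehyde from the ethyl ester; C11–O bond from enolate oxidation; C12 carbinol from the ketone). The tert-butyl ester at C2 must survive the hydride that reduces the C9 ester.

7 to 4 to 2 plus 3, and 2 to 1: C10–C11 and C1–C14 are cut (Diels–Alder retron). The enone comes from the silyl enol ether of the adduct and the C2 ester from the formyl group. Ring A, the quaternary C1, the trans C1/C10 relationship and the absolute configuration all come from one catalytic step on commercial materials, and C2 (aldehyde) and C9 (ester) are born differentiated.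

## Other disconnections considered

Alternative 1: The cut is through C10–C11 and C1–C14 of ring A. In the forward sense diene A1, (1E,3Z)-1-ethoxy-3-(trimethylsilyloxy)penta-1,3-diene, would add thermally to dimethyl mesaconate A2, and acid work-up would expel ethanol to give enone diester A3.
- In favour: C1, the trans C1/C10 relationship and the enone would arise in one step from a cheap diester. The enone needs no separate dehydrogenation, so on this point the alternative is better than the sequence 2 to 4 to 5, which needs step 3.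
- Against: the thermal addition is racemic, the two esters (C2 and C9) are not differentiated, and as a strategy-bearing step it leaves ring B, the Z olefin and the lactone untouched.
- Comparison: on structure it solves only ring A. On mechanism it is the equal of step 2 of the chosen plan, which is the same kind of [4+2] with the same regiochemical logic. The chosen variant gives up the direct enone for catalyst-set absolute configuration and an aldehyde/ester pair that can be told apart. Once a resolution and an ester differentiation are counted, step economy up to 13 should be about equal.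

Alternative 2: The cut is the C8–C17 bond of ring C, with C7 and C8 taken from the chiral pool. Rh2(OAc)4 (dirhodium tetraacetate, divalent rhodium) would decompose diazoacetate A4, a D-erythronic acid derivative, and the carbenoid would insert into the C8–H bond next to the acetonide oxygen to give spiro lactone A5 with retention.
- In favour: the tertiary C8–O centre and C7 would be fixed early by a stereospecific, five-ring-selective insertion. This is better than the chosen plan exactly where that plan is weakest, because the chosen plan sets C7 and C8 late on a mobile ring (steps 24 and 26).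
- Against: A5 holds only C6 to C9, C17 and C19. The methyl on C17, the C9 stereocentre, the union with a hindered ring A partner at C10 and the closure of ring B all remain, and the closure would have to be done beside a base-sensitive β-oxygenated lactone.
- Comparison: on mechanism the two key steps are equally reliable concerted events. On structure A5 solves the lactone but not the medium ring, and the chosen plan does the reverse. On step economy the extra fragment coupling and a separate macrocyclisation are expected to make this route longer.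

Alternative 3: The cut is C6–C7. CrCl2 with catalytic NiCl2 (divalent chromium, divalent nickel) would convert the Z vinyl iodide of seco aldehyde A6 into a vinylchromium species that adds to the C7 aldehyde. This closes ring B and gives hydroxy ester A7, which would then lactonise.
- In favour: the Z geometry is built into A6 and transferred with retention. This is better than the chosen plan, where geometry depends on the shape of a transition state. The mild organochromium step tolerates acetates, the enone and free tertiary hydroxyls, so the endgame would be shorter, which is also better. C8 and C17 would be made under acyclic control.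
- Against: A6 is a fully functionalised acyclic chain with an α-hydroxy aldehyde on a quaternary carbon. The ten-membered closure needs high dilution and a large excess of chromium. The C7 carbinol is created in the closure with only 1,2-induction from C8.
- Comparison: on structure both plans close ring B in one step. The alternative creates one stereocentre (C7) there under uncertain control; the Claisen creates none but leaves C7, C8 and C17 for later. On mechanism an ionic addition on a floppy chain is less predictable than a concerted shift. On step economy the shorter endgame is offset by the long build of A6, so the two should be comparable.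

Key step: step 19

Remarks on the chemistry (assumptions, one line each):
- Briarane numbering is used; α/β refer to the usual flat drawing with the C1 methyl β. The target is 2α-OAc, 7α-O (7β-H), 8α-OH, 9α-OAc, 10α-H, 11α-OH, 11β-CH3, 17α-CH3, that is (1S,2R,5Z,7S,8S,9R,10S,11S,17R).
- Atom bookkeeping of the key step: the ring grows by two members (eight to ten). C3, C4 and C5 enter the ring and the ring oxygen leaves it as the C2 carbonyl oxygen, so this is not a four-carbon enlargement; C6 is already a ring atom.
- A precursor masked as dioxolanes at both C8 and C12 with a trimethylsilyl ether at C11 was rejected: the allylic C12 ketal would hydrolyse before the hindered C8 ketal, so the enone would be exposed to base and SmI2. C8 is carried as an aryl ether (oxidative removal) and ring A as the 11,12-diol bis-silyl ether.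
- C6 is erased in step 19. Step 15 should give both C6 epimers; structures are drawn for the (6S) epimer.
- The catalyst antipode in step 2 is assigned by analogy with 2-substituted acroleins; if the mirror-image adduct forms, the (S)-catalyst is used. The reagent antipodes in steps 11 and 20 follow the usual facial models (Si-face allyl transfer from the (+)-α-pinene-derived borane; (S)-CBS gives the alcohol with the larger group placed as in (R)-1-phenylethanol).

## Route

Step 1
Reactants: 1 pent-1-en-3-one
Product: 2 (Z)-3-(triisopropylsilyloxy)penta-1,3-diene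
Conditions: TIPSOTf, Et3N, Et2O, 0 °C
Reagents that add atoms: triisopropylsilyl trifluoromethanesulfonate, CC(C)[Si](C(C)C)(C(C)C)OS(=O)(=O)C(F)(F)F
Why: Soft enolisation of the ethyl ketone with a silyl triflate and an amine should give the 2-silyloxy diene with the Z enol ether, which places the terminal methyl outside in the s-cis diene.

Step 2
Reactants: 2 (Z)-3-(triisopropylsilyloxy)penta-1,3-diene; 3 ethyl (E)-3-methyl-4-oxobut-2-enoate
Product: 4 ethyl 2-formyl-2,6-dimethyl-5-(triisopropylsilyloxy)cyclohex-4-ene-1-carboxylate (ring A: 1β-CH3, 1α-CHO, 10α-H, 10β-CO2Et, 11α-CH3)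
Conditions: (R)-o-tolyl-CBS-oxazaborolidine, Tf2NH (20 mol %), CH2Cl2, −78 to −40 °C
Reagents that add atoms: none
Why: Catalytic enantioselective Diels–Alder reaction of a 2-substituted enal with a 2-silyloxy diene; the boron-bound formyl group directs the nucleophilic diene terminus C11 to C10 and C14 to C1, forming C10–C11 and C1–C14. The E dienophile fixes C2 (CHO) and C9 (CO2Et) trans, the catalyst fixes the absolute sense at C1 and C10, and the C11 methyl centre is of no consequence because C11 is made trigonal in step 6.

Step 3
Reactants: 4 ethyl 2-formyl-2,6-dimethyl-5-(triisopropylsilyloxy)cyclohex-4-ene-1-carboxylate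
Product: 5 ethyl 2-formyl-2,6-dimethyl-5-oxocyclohex-3-ene-1-carboxylate
Conditions: Pd(OAc)2 (10 mol %), O2 (1 atm), DMSO, 60 °C
Reagents that add atoms: none
Why: Saegusa–Ito oxidation; palladium diacetate (divalent palladium) forms the C13 palladium enolate from the silyl enol ether and β-hydride loss from C14 gives the C13=C14 enone regiospecifically. C1 is quaternary, so the olefin cannot move.

Step 4
Reactants: 5 ethyl 2-formyl-2,6-dimethyl-5-oxocyclohex-3-ene-1-carboxylate
Product: 6 6-(ethoxycarbonyl)-1,5-dimethyl-4-oxocyclohex-2-ene-1-carboxylic acid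
Conditions: NaClO2, NaH2PO4, 2-methylbut-2-ene, t-BuOH/H2O, 0 °C to rt
Reagents that add atoms: sodium chlorite, [Na+].[O-]Cl=O
Why: Pinnick oxidation of the neopentylic aldehyde; the enone and ester are inert. The acid is a vinylogous β-keto acid and is esterified at once.

Step 5
Reactants: 6 6-(ethoxycarbonyl)-1,5-dimethyl-4-oxocyclohex-2-ene-1-carboxylic acid
Product: 7 1-tert-butyl 2-ethyl 1,3-dimethyl-4-oxocyclohex-5-ene-1,2-dicarboxylate
Conditions: Cl3CC(=NH)O-t-Bu, BF3·OEt2 (cat.), CH2Cl2/cyclohexane, rt
Reagents that add atoms: tert-butyl 2,2,2-trichloroacetimidate, CC(C)(C)OC(=N)C(Cl)(Cl)Cl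
Why: O-alkylation of the acid by the imidate is insensitive to hindrance at the acyl carbon. The tert-butyl ester on quaternary C1 is the element that later tells C2 from C9.

Step 6
Reactants: 7 1-tert-butyl 2-ethyl 1,3-dimethyl-4-oxocyclohex-5-ene-1,2-dicarboxylate
Product: 8 1-tert-butyl 2-ethyl 3-hydroxy-1,3-dimethyl-4-oxocyclohex-5-ene-1,2-dicarboxylate (11α-OH, 11β-CH3)
Conditions: KN(SiMe3)2, THF, −78 °C; 2-(phenylsulfonyl)-3-phenyloxaziridine, −78 °C
Reagents that add atoms: 2-(phenylsulfonyl)-3-phenyloxaziridine, O=S(=O)(c1ccccc1)N1OC1c1ccccc1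
Why: Oxidation of the cross-conjugated enolate (the only α′ hydrogen is on C11) with an N-sulfonyl oxaziridine. The oxidant should enter anti to the pseudo-axial β ester on C10 and away from the β methyl on C1, which sets 11α-OH.

Step 7
Reactants: 8 1-tert-butyl 2-ethyl 3-hydroxy-1,3-dimethyl-4-oxocyclohex-5-ene-1,2-dicarboxylate
Product: 9 1-tert-butyl 2-ethyl 3,4-dihydroxy-1,3-dimethylcyclohex-5-ene-1,2-dicarboxylate (11α-OH, 12β-OH)
Conditions: NaBH4, CeCl3·7H2O, MeOH, −40 °C
Reagents that add atoms: none
Why: Luche 1,2-reduction of the enone; hydride should enter anti to the pseudo-axial C10 ester to give the 12β-carbinol. This centre is temporary (it is re-oxidised in step 28), so its configuration is not critical.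

Step 8
Reactants: 9 1-tert-butyl 2-ethyl 3,4-dihydroxy-1,3-dimethylcyclohex-5-ene-1,2-dicarboxylate
Product: 11 ring A diester bis-silyl ether (12β-OTBS 11α-OTES), via 12-O-silyl mono-ether 10 (not isolated)
Conditions: TBSOTf (1.1 equiv), 2,6-lutidine, CH2Cl2, −78 °C; then TESOTf, 0 °C to rt
Reagents that add atoms: tert-butyldimethylsilyl trifluoromethanesulfonate, CC(C)(C)[Si](C)(C)OS(=O)(=O)C(F)(F)F; triethylsilyl trifluoromethanesulfonate, CC[Si](CC)(CC)OS(=O)(=O)C(F)(F)F
Why: The secondary allylic hydroxyl is silylated far faster than the tertiary one, so sequential addition of the two silyl triflates gives the mixed ether in one flask. A labile silyl group on the tertiary oxygen eases the final deprotection and blocks lactonisation of 11-OH onto the cis C2 carboxyl.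

Step 9
Reactants: 11 ring A diester bis-silyl ether
Product: 12 ring A C9 primary alcohol (tert-butyl 6-(hydroxymethyl) ester, 12β-OTBS, 11α-OTES)
Conditions: LiBH4, THF/MeOH, 0 to 40 °C
Reagents that add atoms: none
Why: Lithium borohydride reduces the ethyl ester but not a tert-butyl ester on a quaternary carbon, so C9 alone is reduced.

Step 10
Reactants: 12 ring A C9 primary alcohol
Product: 13 ring A C9 aldehyde
Conditions: Dess–Martin periodinane, NaHCO3, CH2Cl2, 0 °C to rt
Reagents that add atoms: none
Why: Buffered hypervalent iodine oxidation of a hindered primary alcohol, without epimerisation at C10 or loss of the silyl ethers.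

Step 11
Reactants: 13 ring A C9 aldehyde; 14 1-(allyloxy)-4-methoxybenzene
Product: 16 (8R,9R)-syn 9-hydroxy-8-(4-methoxyphenoxy) homoallyl adduct with C7=C6 vinyl, via allylborane 15 (not isolated)
Conditions: 14, s-BuLi, THF, −78 °C; (−)-Ipc2BOMe; BF3·OEt2; then 13, −78 °C to rt; NaOH, H2O2
Reagents that add atoms: none
Why: Brown γ-alkoxyallylboration: the Z allylborane reacts through a closed chair transition state to form C8–C9 with syn O/O topology. The isopinocampheyl groups from (+)-α-pinene direct attack to the Si face of the aldehyde and set 9R; reagent control is needed because C10 is flanked by two nearly equivalent quaternary carbons.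

Step 12
Reactants: 16 (8R,9R)-syn adduct
Product: 17 9-O-TBS ether of 16
Conditions: TBSOTf, 2,6-lutidine, CH2Cl2, 0 °C
Reagents that add atoms: tert-butyldimethylsilyl trifluoromethanesulfonate, CC(C)(C)[Si](C)(C)OS(=O)(=O)C(F)(F)F
Why: Silyl triflate protection of a hindered secondary alcohol; the C9 oxygen stays masked until the last steps.

Step 13
Reactants: 17 9-O-TBS ether
Product: 18 C6 primary alcohol
Conditions: 9-BBN, THF, rt; NaOH, H2O2, 0 °C
Reagents that add atoms: hydrogen peroxide, OO
Why: Anti-Markovnikov hydroboration–oxidation of the terminal vinyl group. The bulky borane should leave the hindered cis-disubstituted C13=C14 olefin alone.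

Step 14
Reactants: 18 C6 primary alcohol
Product: 19 C6 aldehyde
Conditions: Dess–Martin periodinane, NaHCO3, CH2Cl2, 0 °C
Reagents that add atoms: none
Why: Buffered oxidation; the β-aryloxy aldehyde is used directly to avoid base-induced loss of the phenoxide.

Step 15
Reactants: 19 C6 aldehyde
Product: 20 (6S)-6-hydroxy-6-isopropenyl chain compound (C5=C4 with C16 methyl)
Conditions: CH2=C(CH3)MgBr, THF, −78 °C
Reagents that add atoms: isopropenylmagnesium bromide, C=C(C)[Mg]Br
Why: Grignard addition to the aldehyde forms C5–C6; the tert-butyl ester on quaternary carbon is inert at this temperature. Little 1,3-induction is expected, so both C6 epimers should form; the (6S) epimer is carried on and the (6R) epimer is kept for the alternative closure described at the end.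

Step 16
Reactants: 20 (6S)-carbinol tert-butyl ester
Product: 22 (6S)-seco acid, via bis-trimethylsilyl derivative 21 (not isolated)
Conditions: TMSOTf, 2,6-lutidine, CH2Cl2, 0 °C; then K2CO3, MeOH/H2O; pH 5 buffer
Reagents that add atoms: none
Why: Silyl triflate cleavage of the tert-butyl ester (O-silylation, loss of isobutene) does not depend on acyl hindrance and leaves the silyl and aryl ethers intact. Mild methanolysis then frees the acid and the C6 hydroxyl.

Step 17
Reactants: 22 (6S)-seco acid
Product: 24 ring A-fused eight-membered lactone (C2 carbonyl to O to C6), via mixed anhydride 23 (not isolated)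
Conditions: 2,4,6-Cl3C6H2COCl, Et3N, THF, rt; then DMAP, toluene, 90 °C, slow addition (high dilution)
Reagents that add atoms: none
Why: Yamaguchi macrolactonisation: the acyl pyridinium formed from the mixed anhydride is trapped by the C6 hydroxyl with retention at C6. The trans-disposed branches on ring A and the two fully substituted centres restrict the chain, which should help the eight-membered closure.

Step 18
Reactants: 24 ring A-fused eight-membered lactone
Product: 25 ring A-fused 2-methylene-8-isopropenyloxocane (9α-OTBS, 8β-OAr, 12β-OTBS, 11α-OTES)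
Conditions: Cp2Ti(μ-Cl)(μ-CH2)AlMe2, pyridine, THF/toluene, −40 °C to rt; NaOH aq; basic alumina
Reagents that add atoms: Tebbe reagent, C[Al-]1(C)C[Ti]([Cl+]1)(C1C=CC=C1)C1C=CC=C1
Why: Tebbe methylenation converts the lactone carbonyl into the exocyclic enol ether (C2=C3) through an oxatitanacyclobutane. The lactone is the only carbonyl in 24, and the acid-sensitive product is handled on basic alumina.

Step 19
Reactants: 25 ring A-fused 2-methylene-8-isopropenyloxocane
Product: 26 ring A and ring B bicyclic C2 ketone with 5Z olefin (9α-OTBS, 8β-OAr, 12β-OTBS, 11α-OTES)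
Conditions: degassed xylenes, Et3N (trace), sealed tube, 160–180 °C
Reagents that add atoms: none
Why: The allyl vinyl ether C3=C2–O–C6–C5=C4 undergoes a concerted suprafacial [3,3] shift through a chair-like six-atom array: C3–C4 forms as O–C6 breaks, and the enol ether oxygen becomes the C2 carbonyl. The closest known reaction type is the Claisen ring expansion of 2-methylene-6-vinyltetrahydropyrans to cyclooct-4-enones; here the oxacycle has eight members and the carbocycle ten. Ring B closes by sigmatropic ring enlargement within a bridged bicyclic transition structure in which the five-atom tether C1–C10–C9–C8–C7 spans C2 and C6, so no separate cyclisation mode has to be satisfied. No stereocentre is created, C6 is erased, and the only stereochemical element formed is the C5=C6 geometry. Z geometry is needed and should be secured by the tether: it can bridge the chair only when C7 is pseudo-axial on C6, which places C4 and C7 cis on the new double bond. Chemoselectivity is secured because 25 has a single allyl vinyl ether array and no carbonyl, and the fragment C3=C2–C1–C14=C13 is a 1,4-diene that cannot undergo a competing [3,3] shift. Carbonyl formation supplies the driving force against the strain of the Z-cyclodecenone, and the silyl and aryl ethers are thermally inert.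

Step 20
Reactants: 26 ring A and ring B bicyclic C2 ketone
Product: 27 (2R)-2α-alcohol
Conditions: (S)-2-methyl-CBS-oxazaborolidine, catecholborane, toluene, −78 to −20 °C
Reagents that add atoms: none
Why: Corey–Bakshi–Shibata reduction: the catalyst distinguishes the quaternary C1 flank from the C3 methylene, and the (S)-catalyst should deliver hydride to the face that gives the 2R carbinol. Catecholborane does not hydroborate the two olefins.

Step 21
Reactants: 27 (2R)-2α-alcohol
Product: 28 2α-acetate
Conditions: Ac2O, DMAP, pyridine, CH2Cl2, rt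
Reagents that add atoms: acetic anhydride, CC(=O)OC(C)=O
Why: DMAP-catalysed acetylation of the only free hydroxyl installs the C2 acetate of the target.

Step 22
Reactants: 28 2α-acetate
Product: 29 8β-alcohol
Conditions: (NH4)2Ce(NO3)6, pyridine, MeCN/H2O, 0 °C
Reagents that add atoms: none
Why: Oxidative removal of the 4-methoxyphenyl ether: the arene is oxidised to benzoquinone and the C8–O bond is untouched. Silyl ethers, the acetate and the olefins should survive short buffered exposure.

Step 23
Reactants: 29 8β-alcohol
Product: 30 C8 ketone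
Conditions: Dess–Martin periodinane, NaHCO3, CH2Cl2, 0 °C
Reagents that add atoms: none
Why: Neutral oxidation gives the β,γ-unsaturated ketone without moving the C5=C6 olefin into conjugation.

Step 24
Reactants: 30 C8 ketone
Product: 31 (7S)-7α-hydroxy C8 ketone
Conditions: KN(SiMe3)2, THF, −78 °C; 2-(phenylsulfonyl)-3-phenyloxaziridine, −78 °C
Reagents that add atoms: 2-(phenylsulfonyl)-3-phenyloxaziridine, O=S(=O)(c1ccccc1)N1OC1c1ccccc1
Why: Kinetic deprotonation should occur at the allylic C7 methylene rather than at the hindered silyloxy methine C9, and the dienolate is oxidised at its α carbon by the oxaziridine. Only the outer face of the ring enolate is open, and this peripheral attack is expected to set 7α-O.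

Step 25
Reactants: 31 (7S)-7α-hydroxy C8 ketone
Product: 32 7-O-(2-bromopropanoyl) ester (both epimers at the bromine-bearing carbon)
Conditions: CH3CHBrCOBr, pyridine, CH2Cl2, −30 °C
Reagents that add atoms: 2-bromopropanoyl bromide, CC(Br)C(Br)=O
Why: Acylation of the secondary hydroxyl by an acid bromide under mild base; the tertiary hydroxyls are masked. The bromine-bearing centre is destroyed in the next step, so the racemic reagent is used.

Step 26
Reactants: 32 7-O-(2-bromopropanoyl) ester
Product: 34 ring C lactone (8α-OH 17α-CH3) on the protected ring A and ring B core, via samarium enolate 33 (not isolated)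
Conditions: SmI2 (2.2 equiv), THF, −78 °C; NH4Cl aq
Reagents that add atoms: none
Why: Intramolecular Reformatsky reaction: samarium diiodide (divalent samarium) reduces the C–Br bond faster than any other group, and the trivalent samarium enolate, chelated to the ketone oxygen, adds to C8 to close the γ-lactone and form C8–C17. The tether from 7α-O should deliver the enolate to the face that leaves the new hydroxyl α (trans-fused lactone). The C17 methyl prefers to sit trans to the ring B branch at C8 and can be equilibrated to that position with DBU if needed.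

Step 27
Reactants: 34 ring C lactone, fully silylated
Product: 35 8,9,11,12-tetraol 2-acetate
Conditions: HF·pyridine, pyridine, THF, 0 °C to rt
Reagents that add atoms: none
Why: Buffered fluoride cleavage removes both TBS ethers and the tertiary TES ether in one operation; the acetate and the β-hydroxy lactone are stable to this acidic fluoride source.

Step 28
Reactants: 35 8,9,11,12-tetraol 2-acetate
Product: 36 12-oxo-13-ene triol (9-OH free)
Conditions: MnO2, CH2Cl2, rt
Reagents that add atoms: none
Why: Manganese dioxide oxidises only the allylic C12 carbinol, which restores the ring A enone; the saturated secondary C9–OH and the tertiary hydroxyls are inert.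

Step 29
Reactants: 36 12-oxo-13-ene triol
Product: 37 CNP0255369.2
Conditions: Ac2O, pyridine, DMAP (cat.), CH2Cl2, 0 °C
Reagents that add atoms: acetic anhydride, CC(=O)OC(C)=O
Why: C9–OH is the only secondary hydroxyl left, so controlled acetylation should give the 9-acetate while the tertiary C8 and C11 hydroxyls stay free.

## Compound list

1 | pent-1-en-3-one | CCC(=O)C=C | starting material
2 | (Z)-3-(triisopropylsilyloxy)penta-1,3-diene | C=C/C(O[Si](C(C)C)(C(C)C)C(C)C)=C/C | intermediate
3 | ethyl (E)-3-methyl-4-oxobut-2-enoate | CCOC(=O)/C=C(\C)C=O | starting material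
4 | ethyl 2-formyl-2,6-dimethyl-5-(triisopropylsilyloxy)cyclohex-4-ene-1-carboxylate (1β-CH3, 1α-CHO, 10β-CO2Et, 11α-CH3) | CCOC(=O)[C@@H]1[C@](C)(CC=C(O[Si](C(C)C)(C(C)C)C(C)C)[C@H]1C)C=O | intermediate
5 | ethyl 2-formyl-2,6-dimethyl-5-oxocyclohex-3-ene-1-carboxylate (same configuration) | CCOC(=O)[C@@H]1[C@](C)(C=CC(=O)[C@H]1C)C=O | intermediate
6 | 6-(ethoxycarbonyl)-1,5-dimethyl-4-oxocyclohex-2-ene-1-carboxylic acid (C2 acid on C1) | CCOC(=O)[C@@H]1[C@](C)(C=CC(=O)[C@H]1C)C(=O)O | intermediate
7 | 1-tert-butyl 2-ethyl 1,3-dimethyl-4-oxocyclohex-5-ene-1,2-dicarboxylate (trans esters) | CCOC(=O)[C@@H]1[C@](C)(C=CC(=O)[C@H]1C)C(=O)OC(C)(C)C | intermediate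
8 | 1-tert-butyl 2-ethyl 3-hydroxy-1,3-dimethyl-4-oxocyclohex-5-ene-1,2-dicarboxylate (11α-OH) | CCOC(=O)[C@@H]1[C@](C)(C=CC(=O)[C@@]1(C)O)C(=O)OC(C)(C)C | intermediate
9 | 1-tert-butyl 2-ethyl 3,4-dihydroxy-1,3-dimethylcyclohex-5-ene-1,2-dicarboxylate (11α-OH, 12β-OH) | CCOC(=O)[C@@H]1[C@](C)(C=C[C@H](O)[C@@]1(C)O)C(=O)OC(C)(C)C | intermediate
10 | 12-O-TBS mono-ether of 9 | CCOC(=O)[C@@H]1[C@](C)(C=C[C@H](O[Si](C)(C)C(C)(C)C)[C@@]1(C)O)C(=O)OC(C)(C)C | intermediate
11 | ring A diester, 12β-OTBS, 11α-OTES | CCOC(=O)[C@@H]1[C@](C)(C=C[C@H](O[Si](C)(C)C(C)(C)C)[C@@]1(C)O[Si](CC)(CC)CC)C(=O)OC(C)(C)C | intermediate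
12 | ring A C9 primary alcohol (C2 tert-butyl ester) | OC[C@@H]1[C@](C)(C=C[C@H](O[Si](C)(C)C(C)(C)C)[C@@]1(C)O[Si](CC)(CC)CC)C(=O)OC(C)(C)C | intermediate
13 | ring A C9 aldehyde (C2 tert-butyl ester) | O=C[C@@H]1[C@](C)(C=C[C@H](O[Si](C)(C)C(C)(C)C)[C@@]1(C)O[Si](CC)(CC)CC)C(=O)OC(C)(C)C | intermediate
14 | 1-(allyloxy)-4-methoxybenzene | C=CCOc1ccc(OC)cc1 | starting material
15 | [(Z)-3-(4-methoxyphenoxy)allyl]bis(isopinocampheyl)borane, isopinocampheyl groups from (+)-α-pinene | COc1ccc(O/C=C\CB([C@@H]2C[C@@H]3C[C@H]([C@H]2C)C3(C)C)[C@@H]2C[C@@H]3C[C@H]([C@H]2C)C3(C)C)cc1 | intermediate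
16 | (8R,9R)-syn adduct: 9-OH, 8-O-(4-methoxyphenyl), C7=C6 vinyl, on ring A | C=C[C@@H](Oc1ccc(OC)cc1)[C@H](O)[C@@H]1[C@](C)(C=C[C@H](O[Si](C)(C)C(C)(C)C)[C@@]1(C)O[Si](CC)(CC)CC)C(=O)OC(C)(C)C | intermediate
17 | 9-O-TBS ether of 16 | C=C[C@@H](Oc1ccc(OC)cc1)[C@H](O[Si](C)(C)C(C)(C)C)[C@@H]1[C@](C)(C=C[C@H](O[Si](C)(C)C(C)(C)C)[C@@]1(C)O[Si](CC)(CC)CC)C(=O)OC(C)(C)C | intermediate
18 | C6 primary alcohol | OCC[C@@H](Oc1ccc(OC)cc1)[C@H](O[Si](C)(C)C(C)(C)C)[C@@H]1[C@](C)(C=C[C@H](O[Si](C)(C)C(C)(C)C)[C@@]1(C)O[Si](CC)(CC)CC)C(=O)OC(C)(C)C | intermediate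
19 | C6 aldehyde | O=CC[C@@H](Oc1ccc(OC)cc1)[C@H](O[Si](C)(C)C(C)(C)C)[C@@H]1[C@](C)(C=C[C@H](O[Si](C)(C)C(C)(C)C)[C@@]1(C)O[Si](CC)(CC)CC)C(=O)OC(C)(C)C | intermediate
20 | (6S)-6-hydroxy-6-isopropenyl tert-butyl ester | C=C(C)[C@@H](O)C[C@@H](Oc1ccc(OC)cc1)[C@H](O[Si](C)(C)C(C)(C)C)[C@@H]1[C@](C)(C=C[C@H](O[Si](C)(C)C(C)(C)C)[C@@]1(C)O[Si](CC)(CC)CC)C(=O)OC(C)(C)C | intermediate
21 | trimethylsilyl ester 6-O-trimethylsilyl ether of 22 | C=C(C)[C@@H](O[Si](C)(C)C)C[C@@H](Oc1ccc(OC)cc1)[C@H](O[Si](C)(C)C(C)(C)C)[C@@H]1[C@](C)(C=C[C@H](O[Si](C)(C)C(C)(C)C)[C@@]1(C)O[Si](CC)(CC)CC)C(=O)O[Si](C)(C)C | intermediate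
22 | (6S)-seco acid (C2 acid, 6-OH) | C=C(C)[C@@H](O)C[C@@H](Oc1ccc(OC)cc1)[C@H](O[Si](C)(C)C(C)(C)C)[C@@H]1[C@](C)(C=C[C@H](O[Si](C)(C)C(C)(C)C)[C@@]1(C)O[Si](CC)(CC)CC)C(=O)O | intermediate
23 | mixed anhydride of 22 with 2,4,6-trichlorobenzoic acid | C=C(C)[C@@H](O)C[C@@H](Oc1ccc(OC)cc1)[C@H](O[Si](C)(C)C(C)(C)C)[C@@H]1[C@](C)(C=C[C@H](O[Si](C)(C)C(C)(C)C)[C@@]1(C)O[Si](CC)(CC)CC)C(=O)OC(=O)c1c(Cl)cc(Cl)cc1Cl | intermediate
24 | ring A-fused eight-membered lactone (9α-OTBS, 8β-OAr, 6S-isopropenyl) | CC(C)(C)[Si](C)(C)O[C@@H]1[C@@H]2[C@](C)(C=C[C@H](O[Si](C)(C)C(C)(C)C)[C@@]2(C)O[Si](CC)(CC)CC)C(=O)O[C@H](C(C)=C)C[C@H]1Oc3ccc(OC)cc3 | intermediate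
25 | ring A-fused 2-methylene-8-isopropenyloxocane (key-step precursor) | CC(C)(C)[Si](C)(C)O[C@@H]1[C@@H]2[C@](C)(C=C[C@H](O[Si](C)(C)C(C)(C)C)[C@@]2(C)O[Si](CC)(CC)CC)C(=C)O[C@H](C(C)=C)C[C@H]1Oc3ccc(OC)cc3 | intermediate
26 | ring A and ring B bicyclic C2 ketone, 5Z (key-step product) | CC(C)(C)[Si](C)(C)O[C@@H]1[C@@H]2[C@](C)(C=C[C@H](O[Si](C)(C)C(C)(C)C)[C@@]2(C)O[Si](CC)(CC)CC)C(=O)CC/C(C)=C\C[C@H]1Oc3ccc(OC)cc3 | intermediate
27 | (2R)-2α-alcohol | CC(C)(C)[Si](C)(C)O[C@@H]1[C@@H]2[C@](C)(C=C[C@H](O[Si](C)(C)C(C)(C)C)[C@@]2(C)O[Si](CC)(CC)CC)[C@H](O)CC/C(C)=C\C[C@H]1Oc3ccc(OC)cc3 | intermediate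
28 | 2α-acetate | CC(C)(C)[Si](C)(C)O[C@@H]1[C@@H]2[C@](C)(C=C[C@H](O[Si](C)(C)C(C)(C)C)[C@@]2(C)O[Si](CC)(CC)CC)[C@H](OC(C)=O)CC/C(C)=C\C[C@H]1Oc3ccc(OC)cc3 | intermediate
29 | 8β-alcohol | CC(C)(C)[Si](C)(C)O[C@@H]1[C@@H]2[C@](C)(C=C[C@H](O[Si](C)(C)C(C)(C)C)[C@@]2(C)O[Si](CC)(CC)CC)[C@H](OC(C)=O)CC/C(C)=C\C[C@H]1O | intermediate
30 | C8 ketone | CC(C)(C)[Si](C)(C)O[C@@H]1[C@@H]2[C@](C)(C=C[C@H](O[Si](C)(C)C(C)(C)C)[C@@]2(C)O[Si](CC)(CC)CC)[C@H](OC(C)=O)CC/C(C)=C\CC1=O | intermediate
31 | (7S)-7α-hydroxy C8 ketone | CC(C)(C)[Si](C)(C)O[C@@H]1[C@@H]2[C@](C)(C=C[C@H](O[Si](C)(C)C(C)(C)C)[C@@]2(C)O[Si](CC)(CC)CC)[C@H](OC(C)=O)CC/C(C)=C\[C@H](O)C1=O | intermediate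
32 | 7-O-(2-bromopropanoyl) ester (both epimers at CHBr) | CC(C)(C)[Si](C)(C)O[C@@H]1[C@@H]2[C@](C)(C=C[C@H](O[Si](C)(C)C(C)(C)C)[C@@]2(C)O[Si](CC)(CC)CC)[C@H](OC(C)=O)CC/C(C)=C\[C@H](OC(=O)C(C)Br)C1=O | intermediate
33 | samarium ester enolate of 32 (enolate geometry undefined) | CC(C)(C)[Si](C)(C)O[C@@H]1[C@@H]2[C@](C)(C=C[C@H](O[Si](C)(C)C(C)(C)C)[C@@]2(C)O[Si](CC)(CC)CC)[C@H](OC(C)=O)CC/C(C)=C\[C@H](OC(=CC)O[Sm](I)I)C1=O | intermediate
34 | ring C lactone, 8α-OH, 17α-CH3, with 9-OTBS, 12-OTBS, 11-OTES | CC(C)(C)[Si](C)(C)O[C@@H]1[C@@H]2[C@](C)(C=C[C@H](O[Si](C)(C)C(C)(C)C)[C@@]2(C)O[Si](CC)(CC)CC)[C@H](OC(C)=O)CC/C(C)=C\[C@@H]2OC(=O)[C@H](C)[C@]21O | intermediate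
35 | 8,9,11,12-tetraol 2-acetate | O[C@@H]1[C@@H]2[C@](C)(C=C[C@H](O)[C@@]2(C)O)[C@H](OC(C)=O)CC/C(C)=C\[C@@H]2OC(=O)[C@H](C)[C@]21O | intermediate
36 | 12-oxo-13-ene 8,9,11-triol 2-acetate | O[C@@H]1[C@@H]2[C@](C)(C=CC(=O)[C@@]2(C)O)[C@H](OC(C)=O)CC/C(C)=C\[C@@H]2OC(=O)[C@H](C)[C@]21O | intermediate
37 | CNP0255369.2, (1S,2R,5Z,7S,8S,9R,10S,11S,17R)-2,9-diacetoxy-8,11-dihydroxy-12-oxobriara-5,13-dien-19,7-olide | CC(=O)O[C@@H]1[C@@H]2[C@](C)(C=CC(=O)[C@@]2(C)O)[C@H](OC(C)=O)CC/C(C)=C\[C@@H]2OC(=O)[C@H](C)[C@]21O | target

## Step count and least certain steps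

Total step count: 29 (29 isolated products, five intermediates not isolated). Longest linear sequence: 29 steps, from 1 to 37; 3 and 14 enter as commercial partners.

Step 19 (key step). The likely failure is loss of geometric control: the tether may also reach a C7-equatorial chair or a boat array and give the E olefin. The allylic C6–O bond may also ionise at the temperature needed, leading to elimination or a formal 1,3-shift. Ten-membered products are an extension of the secure eight-membered cases. Fallback (ring closure by metathesis at C5=C6 instead of the sigmatropic closure at C3–C4), setting out from 19: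
- Wittig methylenation (Ph3P=CH2) should give the terminal alkene F1.
- TMSOTf/2,6-lutidine gives the trimethylsilyl ester F2, which is hydrolysed on work-up to the acid F3.
- 3-Methylbut-3-enyllithium (2.2 equiv) converts the hindered acid into the dienyl ketone F4.
- Ring-closing metathesis with the second-generation Grubbs catalyst (H2IMes)(PCy3)Cl2Ru=CHPh at high dilution comes back to the route at 26; the less strained Z ring olefin is expected.

Step 17. The likely failures are oligomerisation in place of eight-membered closure, and transfer of the aroyl instead of the neopentylic acyl group from the mixed anhydride to the C6 hydroxyl. Closure is also slowed because ring A must adopt the conformer with the C2 and C9 branches gauche. Fallback (activation of the alcohol instead of the acid), setting out from 19: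
- The (6R) carbinol F5, the other epimer from step 15, is taken.
- The conditions of step 16 convert it through the silyl derivative F6 into the (6R) seco acid F7.
- Mitsunobu lactonisation (PPh3, DIAD, toluene, high dilution) closes the ring with inversion at C6 and comes back at 24.

Step 24. The likely failures are poor facial selectivity in the oxidation of the ring dienolate (ring conformation is the only control element), competing enolisation towards C9, and migration of the olefin into conjugation. Fallback (inversion at the C–O bond instead of facial control), setting out from 30: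
- If the 7β-hydroxy epimer F8 is the main product, Mitsunobu esterification with 2-bromopropanoic acid (PPh3, DIAD) inverts C7 and comes back at 32.

Step 26. The likely failures are attack on the wrong face of the C8 carbonyl (cis-fused lactone), reductive cleavage by SmI2 of the C–O bonds α to the ketone, and retro-aldol opening on work-up. Fallback (intermolecular addition, then lactonisation), setting out from 31:
- TESOTf/2,6-lutidine gives the 7-O-triethylsilyl ketone F9.
- The cerium-modified lithium enolate of ethyl propanoate (LDA, CeCl3, THF, −78 °C) adds to C8 from the ring periphery to give the β-hydroxy ester F10.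
- HF·pyridine removes all silyl groups, the freed 7-hydroxyl closes the lactone, and the route is rejoined at 35.

## Further compounds

F1 | step 19 | terminal alkene from methylenation of 19 | C=CC[C@@H](Oc1ccc(OC)cc1)[C@H](O[Si](C)(C)C(C)(C)C)[C@@H]1[C@](C)(C=C[C@H](O[Si](C)(C)C(C)(C)C)[C@@]1(C)O[Si](CC)(CC)CC)C(=O)OC(C)(C)C
F2 | step 19 | trimethylsilyl ester of F3 | C=CC[C@@H](Oc1ccc(OC)cc1)[C@H](O[Si](C)(C)C(C)(C)C)[C@@H]1[C@](C)(C=C[C@H](O[Si](C)(C)C(C)(C)C)[C@@]1(C)O[Si](CC)(CC)CC)C(=O)O[Si](C)(C)C
F3 | step 19 | alkenyl C2 acid | C=CC[C@@H](Oc1ccc(OC)cc1)[C@H](O[Si](C)(C)C(C)(C)C)[C@@H]1[C@](C)(C=C[C@H](O[Si](C)(C)C(C)(C)C)[C@@]1(C)O[Si](CC)(CC)CC)C(=O)O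
F4 | step 19 | dienyl C2 ketone (3-methylbut-3-enyl ketone) | C=CC[C@@H](Oc1ccc(OC)cc1)[C@H](O[Si](C)(C)C(C)(C)C)[C@@H]1[C@](C)(C=C[C@H](O[Si](C)(C)C(C)(C)C)[C@@]1(C)O[Si](CC)(CC)CC)C(=O)CCC(C)=C
F5 | step 17 | (6R) epimer of 20 | C=C(C)[C@H](O)C[C@@H](Oc1ccc(OC)cc1)[C@H](O[Si](C)(C)C(C)(C)C)[C@@H]1[C@](C)(C=C[C@H](O[Si](C)(C)C(C)(C)C)[C@@]1(C)O[Si](CC)(CC)CC)C(=O)OC(C)(C)C
F6 | step 17 | trimethylsilyl ester 6-O-trimethylsilyl ether of F7 | C=C(C)[C@H](O[Si](C)(C)C)C[C@@H](Oc1ccc(OC)cc1)[C@H](O[Si](C)(C)C(C)(C)C)[C@@H]1[C@](C)(C=C[C@H](O[Si](C)(C)C(C)(C)C)[C@@]1(C)O[Si](CC)(CC)CC)C(=O)O[Si](C)(C)C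
F7 | step 17 | (6R) seco acid | C=C(C)[C@H](O)C[C@@H](Oc1ccc(OC)cc1)[C@H](O[Si](C)(C)C(C)(C)C)[C@@H]1[C@](C)(C=C[C@H](O[Si](C)(C)C(C)(C)C)[C@@]1(C)O[Si](CC)(CC)CC)C(=O)O
F8 | step 24 | (7R)-7β-hydroxy C8 ketone (7-epimer of 31) | CC(C)(C)[Si](C)(C)O[C@@H]1[C@@H]2[C@](C)(C=C[C@H](O[Si](C)(C)C(C)(C)C)[C@@]2(C)O[Si](CC)(CC)CC)[C@H](OC(C)=O)CC/C(C)=C\[C@@H](O)C1=O
F9 | step 26 | 7-O-triethylsilyl ether of 31 | CC(C)(C)[Si](C)(C)O[C@@H]1[C@@H]2[C@](C)(C=C[C@H](O[Si](C)(C)C(C)(C)C)[C@@]2(C)O[Si](CC)(CC)CC)[C@H](OC(C)=O)CC/C(C)=C\[C@H](O[Si](CC)(CC)CC)C1=O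
F10 | step 26 | 8-hydroxy ethyl ester from propanoate addition to F9 (open lactone) | CC(C)(C)[Si](C)(C)O[C@@H]1[C@@H]2[C@](C)(C=C[C@H](O[Si](C)(C)C(C)(C)C)[C@@]2(C)O[Si](CC)(CC)CC)[C@H](OC(C)=O)CC/C(C)=C\[C@H](O[Si](CC)(CC)CC)[C@@]1(O)[C@@H](C)C(=O)OCC
A1 | alternative 1 | (1E,3Z)-1-ethoxy-3-(trimethylsilyloxy)penta-1,3-diene | CCO/C=C/C(O[Si](C)(C)C)=C/C
A2 | alternative 1 | dimethyl mesaconate | COC(=O)/C=C(\C)C(=O)OC
A3 | alternative 1 | dimethyl trans-1,3-dimethyl-4-oxocyclohex-5-ene-1,2-dicarboxylate | COC(=O)[C@@H]1[C@](C)(C=CC(=O)[C@H]1C)C(=O)OC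
A4 | alternative 2 | methyl 2-O-(diazoacetyl)-3,4-O-isopropylidene-D-erythronate | COC(=O)[C@H](OC(=O)C=[N+]=[N-])[C@H]1COC(C)(C)O1
A5 | alternative 2 | spiro-acetonide γ-lactone ester holding C6 to C9, C17 and C19 | COC(=O)[C@@H]1OC(=O)C[C@@]12COC(C)(C)O2
A6 | alternative 3 | seco (Z)-vinyl iodide C7 aldehyde | CC(=O)O[C@H]([C@@H]1[C@](C)(C=CC(=O)[C@@]1(C)O)[C@H](OC(C)=O)CC/C(C)=C\I)[C@@](O)(C=O)[C@@H](C)C(=O)OC
A7 | alternative 3 | ring B 7-hydroxy methyl ester (open lactone) | CC(=O)O[C@@H]1[C@@H]2[C@](C)(C=CC(=O)[C@@]2(C)O)[C@H](OC(C)=O)CC/C(C)=C\[C@H](O)[C@@]1(O)[C@@H](C)C(=O)OC
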